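Count the partner each flask has met alongside its minutes.

| setting | epsilon | beta | alpha | gamma | summer | winter | autumn | spring |
|---|---|---|---|---|---|---|---|---|
| substrate | 20 mM | 20 mM | 20 mM | 10 mM | 20 mM | 20 mM | 20 mM | 20 mM (fed, over 3.0 min) |
| partner | 5 equiv | 7 equiv | 11 equiv | 5 equiv | 5.00 equiv (in portions, 3, over 3.0 min) | 5.00 equiv (fed, over 3.0 min) | 5.00 equiv | 5.00 equiv |
| remark | run made earlier | run made earlier | run made earlier | run made earlier | first portion at the start, last at 3.0 min | all else is in the flask from the start; the feed brings no volume worth counting | everything together at the start | all else is in the flask from the start; the feed brings no volume worth counting |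
| time |  |  |  |  | 15 min | 15 min | 15 min | 15 min |

| run | time / min | double product / % |
|---|---|---|
| epsilon | 0.500 | 0 |
| epsilon | 1.33 | 2.7 |
| epsilon | 2.50 | 4.1 |
| epsilon | 4.00 | 11.0 |
| epsilon | 5.00 | 11.7 |
| epsilon | 8.00 | 17.6 |
| epsilon | 10.0 | 17.6 |
| beta | 0.833 | 0.1 |
| beta | 2.50 | 10.1 |
| beta | 4.00 | 15.2 |
| beta | 6.00 | 20.3 |
| beta | 10.0 | 22.5 |
| beta | 12.0 | 19.8 |
| beta | 15.0 | 19.0 |
| alpha | 0.833 | 3.2 |
| alpha | 2.50 | 16.8 |
| alpha | 4.00 | 22.8 |
| alpha | 6.00 | 25.1 |
| alpha | 10.0 | 17.6 |
| alpha | 12.0 | 12.5 |
| alpha | 15.0 | 12.1 |
| gamma | 1.33 | 0 |
| gamma | 2.50 | 0 |
| gamma | 4.00 | 4.4 |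
| gamma | 8.00 | 7.6 |
| gamma | 15.0 | 13.3 |

(scatter of a reading: 1 percentage point)



- which flask leads in amount of double product, in percent of the substrate charged ("all alike" within 1.5 percentage points) (summer / winter / autumn / spring / all alike)
- how much double product is there at the end, in percent of the substrate charged: summer
- how much double product is there at the end, in percent of the substrate charged: winter
- how much double product is there at the end, in percent of the substrate charged: autumn
- how much double product is there at the end, in percent of the substrate charged: spring

I took the charged concentration of partner multiplied by the time as the exposure, which for autumn came to 1500 mM·min. With partner in excess at 5.00 equiv, I treated the steps that take partner as pseudo-first-order in the other reactant, so exposure served as a rough clock for those steps. But it stayed rough: gamma at 750 mM·min read 13.3%, and epsilon at 800 mM·min read 17.6%.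

The highest readings of double product came at 800 mM·min to 1000 mM·min in epsilon, 1320 mM·min in alpha and 1400 mM·min in beta. But the heights read differently: 17.6%, 25.1% and 22.5%. So exposure placed the top only roughly and did not give its height, and autumn's exposure lay past these.

The dosed flasks start late, though. A steady feed holds its material back by 1.50 min on average, half the feed time, and summer's portions, at the start, midway and at the end, average the same. That took 150 mM·min off the exposure of each. Beta's fall, from 22.5% at 10.0 min to 19.0% at 15.0 min, scaled to that loss, gave 0.75 percentage points, smaller than the margin of 1.5 points. So I reckoned each dosed flask slightly above autumn, yet alike.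

The forecast said all alike, with autumn 16.5%, summer 16.5%, winter 16.5% and spring 17%: “Each 3-minute dosing acts mostly as a 1.5-minute delay, which barely matters near the maximum.” It said partner feeding may lose slightly, where I had it gain.

The flasks came out all alike: autumn 18.5%, summer 18.7%, winter 18.9%, spring 19.0%.

    substrate + partner → first product + by-product (k = 3.50 M⁻¹ min⁻¹)
    partner + first product → double product + by-product (k = 0.944 M⁻¹ min⁻¹)
    first product → side product (k = 0.0923 min⁻¹)
    partner + tris adduct → tetra adduct + by-product (k = 6.64 M⁻¹ min⁻¹)
    partner + double product → tris adduct + by-product (k = 1.19 M⁻¹ min⁻¹)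

First product stood at 19.6% in summer at 15.0 min, against 16.3% in autumn. Raised alone, partner moved summer's answer by 5 points at 9.80 equiv, an exposure of 2940 mM·min. Summer read at 40 min, an exposure of 4000 mM·min, held 5.47% double product.

The earlier runs and the new flask stem from a simulated flask on assumed constants, noise included.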